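The target is cut at two bonds, C5–C7 and C8–C9, which one cycloaddition can form together (ring A = trione C1–C6 with spiro C5; ring B = C5, C7–C11; ring C = C8, C9, C12–C14). Because spiro C5 lies one CH2 (C7) away from the cis ring-fusion pair C8/C9, an intramolecular Diels–Alder reaction of a C5-dienylidene trione (diene C5=C11–C10=C9, dienophile C8=C7, tether C12–C14) closes rings B and C and sets C5, C8 and C9 in one operation. The precursor, the Knoevenagel adduct of a dearomatised acylphloroglucinol with (S,E)-8-oxolinalool, is formed and cyclised in one flask, its 2H-pyran valence isomer serving as a reversible store.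

Key step: step 4

Remark: enolised triones are drawn in one tautomer throughout, and 11 is drawn as the pyran closed through the C6 oxygen; if closure through the C4 oxygen competes, the pyrans and the C5=C11 geometries of 10 are taken to equilibrate under the conditions of step 4 (ring opening, reversible amine addition), and the spiro selectivity then rests on the transition-state preference given there.

Step 1
Reactants: 1 (S)-linalool
Product: 3 (S,E)-8-oxolinalool, via (S,E)-8-hydroxylinalool 2 (not isolated)
Conditions: SeO2 (0.1 equiv), t-BuOOH (2 equiv), salicylic acid (0.1 equiv), CH2Cl2, rt; filter; then MnO2 (10 equiv), CH2Cl2, rt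
Reagents that add atoms: tert-butyl hydroperoxide, CC(C)(C)OO
Why: Catalytic SeO2 with t-BuOOH performs the Riley allylic oxidation (ene reaction, then [2,3]-sigmatropic shift) selectively at the (E)-methyl group of the trisubstituted alkene, and MnO2 converges the allylic alcohol 2 with any enal already formed to 3, while the tertiary carbinol centre and the vinyl group are not touched.

Step 2
Reactants: 4 (R)-2-methylbutanoic acid; 5 2-methylphloroglucinol
Product: 7 (2R)-2-methyl-1-(2,4,6-trihydroxy-3-methylphenyl)butan-1-one, via (R)-2-methylbutanoyl chloride 6 (not isolated)
Conditions: (COCl)2, DMF (cat.), CH2Cl2, 0 °C to rt; concentrate; then 5, AlCl3 (3.5 equiv), PhNO2/CH2Cl2, 0 °C to rt; aq HCl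
Reagents that add atoms: none
Why: Friedel–Crafts C-acylation of the strongly activated arene at one of its two equivalent free positions should give a single regioisomer, the first acyl group suppresses a second acylation, and mild formation and use of the acid chloride should keep the α-stereocentre intact.

Step 3
Reactants: 7 (2R)-2-methyl-1-(2,4,6-trihydroxy-3-methylphenyl)butan-1-one; 8 prenyl acetate
Product: 9 dearomatised trione (ring A: C1 acyl, C2 enolic C–OH, C3 quaternary with methyl and prenyl, C4 and C6 C=O, C5 CH2)
Conditions: Pd2(dba)3 (2.5 mol %), (R,R)- or (S,S)-N,N′-(cyclohexane-1,2-diyl)bis[2-(diphenylphosphanyl)benzamide] (7.5 mol %; the antipode that delivers (3S)-9), Et3N (1.1 equiv), THF, 0 °C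
Reagents that add atoms: none
Why: In this Tsuji–Trost asymmetric allylic alkylation with dearomatisation, zerovalent palladium ionises 8 to the 1,1-dimethylallyl complex, the phenolate of 7 attacks its unsubstituted terminus through the most electron-rich ring carbon (methyl-bearing C3), and the chiral bisphosphine pocket selects the face so that C3 is set as (S), any C3 epimer being a diastereomer (because of the acyl centre) that can be removed.

Step 4
Reactants: 9 dearomatised trione; 3 (S,E)-8-oxolinalool
Product: 12 spiro tricycle, via dienylidene trione 10 (not isolated), via 2H-pyran valence isomer 11 (not isolated)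
Conditions: ethylenediammonium diacetate (20 mol %), 4 Å MS, PhMe, rt to 40 °C; then PhMe (to 0.01 M), BHT (cat.), 110 °C
Reagents that add atoms: none
Why: Amine-catalysed Knoevenagel condensation at C5 of 9, the only CH2 between two carbonyls, gives the 1,1-diacyl diene 10, which rests at room temperature as its 2H-pyran valence isomer 11 (oxa-6π electrocyclisation) and is released again on heating, whereupon its diene C5=C11–C10=C9 adds the tethered C8=C7 vinyl group in a concerted, inverse-electron-demand intramolecular Diels–Alder reaction. The closest known reaction types are the domino Knoevenagel/cycloaddition chemistry of alkylidene 1,3-dicarbonyl compounds and the thermal cycloaddition of nona-1,3,8-trienes. Ring B closes as the six-membered cycloaddition ring (new bonds C5–C7 and C8–C9) and ring C as the five-membered ring spanned by the three-atom tether C12–C13–C14, whereas hetero-cycloaddition through O=C–C5=C11 would demand a seven-membered tether ring and the pyran is only a reversible store. C8 and C9 should become cis because C5 carries a carbonyl in the inside position, as the terminus of a (Z)-diene does, and that group clashes with the tether in the trans-fused transition state, while their sense relative to the fixed C14 centre should follow from placing the small hydroxyl, not the methyl, in the crowded concave position near the C10 methyl, which puts the C14 methyl on the convex face. C5 is set by the C5=C11 geometry, with C6 inside and the C4 ketone outside (trans to C10), as opening of 11 delivers it; this should also be the more reactive array, because only the outside carbonyl stays coplanar with the diene and the isolated C4 ketone withdraws more strongly than the vinylogous-acid C6 carbonyl. The step therefore needs cis fusion, C14-controlled face selection and cycloaddition through the C4-outside geometry, and it relies on the free tertiary hydroxyl, the C10 methyl and the pyran regiochemistry.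

Step 5
Reactants: 12 spiro tricycle
Product: 13 syn-epoxide (oxirane across C10–C11 on the ring B face that carries ring C)
Conditions: VO(acac)2 (10 mol %), t-BuOOH (1.5 equiv, decane), CH2Cl2, 0 °C to rt
Reagents that add atoms: tert-butyl hydroperoxide, CC(C)(C)OO
Why: In this hydroxyl-directed epoxidation (bishomoallylic mode), the concave C14 alkoxide binds the pentavalent vanadium tert-butylperoxide and delivers oxygen to the C10=C11 face syn to ring C, which sets C10 and C11, leaves the undirected prenyl alkene and the electron-poor enol alone, and gives an epoxide that the C14 hydroxyl cannot open because backside approach is impossible.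

Step 6
Reactants: 13 syn-epoxide
Product: 14 CNP0236509.3 (target)
Conditions: LiEt3BH (5 equiv), THF, 0 °C to rt; aq NH4Cl, then citric acid to pH 4
Reagents that add atoms: none
Why: The first equivalents turn the enolised triketone and the hydroxyls into lithium salts, the anionic ring A (whose C4 ketone sits between two quaternary carbons) should then resist hydride, and hydride opens the trisubstituted epoxide by SN2 attack at the secondary C11 anti to oxygen (reductive epoxide opening), so the C10–O bond and the C10 configuration set in step 5 are retained.

Compound list
1 | (S)-linalool, (3S)-3,7-dimethylocta-1,6-dien-3-ol | C=C[C@@](C)(O)CCC=C(C)C | starting material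
2 | (S,E)-8-hydroxylinalool, (2E,6S)-2,6-dimethylocta-2,7-diene-1,6-diol | C=C[C@@](C)(O)CC/C=C(\C)CO | intermediate
3 | (S,E)-8-oxolinalool, (2E,6S)-6-hydroxy-2,6-dimethylocta-2,7-dienal | C=C[C@@](C)(O)CC/C=C(\C)C=O | intermediate
4 | (R)-2-methylbutanoic acid | CC[C@@H](C)C(O)=O | starting material
5 | 2-methylphloroglucinol (2-methylbenzene-1,3,5-triol) | Cc1c(O)cc(O)cc1O | starting material
6 | (R)-2-methylbutanoyl chloride | CC[C@@H](C)C(Cl)=O | intermediate
7 | (2R)-2-methyl-1-(2,4,6-trihydroxy-3-methylphenyl)butan-1-one | CC[C@@H](C)C(=O)c1c(O)cc(O)c(C)c1O | intermediate
8 | prenyl acetate (3-methylbut-2-en-1-yl acetate) | CC(C)=CCOC(C)=O | starting material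
9 | dearomatised trione: C1 (R)-2-methylbutanoyl, C2 enolic OH, C3 quaternary with methyl and prenyl ((S) in the tautomer drawn), C4 and C6 C=O, C5 CH2 | CC[C@@H](C)C(=O)C1=C(O)[C@](C)(CC=C(C)C)C(=O)CC1=O | intermediate
10 | dienylidene trione: 9 condensed at C5 with 3; C5=C11 with the C4 carbonyl trans to C10; C10=C9 (E); chain C12–C13–C14(CH3)(OH)–C8H=C7H2 with C14 (S) | CC[C@@H](C)C(=O)C1=C(O)[C@](C)(CC=C(C)C)C(=O)/C(=C/C(C)=C/CC[C@](C)(O)C=C)C1=O | intermediate
11 | 2H-pyran valence isomer of 10: ring O–C6=C5–C11=C10–C9, C9 as an epimer mixture, other centres as in 10 | CC[C@@H](C)C(=O)C1=C(O)[C@](C)(CC=C(C)C)C(=O)C2=C1OC(CC[C@](C)(O)C=C)C(C)=C2 | intermediate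
12 | spiro tricycle: ring A as in 9, spiro at C5 to a cis-fused hexahydroindene (ring B with C10=C11 and C10 methyl; ring C with C14 methyl carbinol); the C4 carbonyl, C12 and C14 on one face of ring B; C14 hydroxyl concave, cis to C7 | CC[C@@H](C)C(=O)C1=C(O)[C@](C)(CC=C(C)C)C(=O)[C@]2(C[C@@H]3[C@@H](CC[C@]3(C)O)C(C)=C2)C1=O | intermediate
13 | syn-epoxide of 12: oxirane oxygen on C10 and C11 on the ring B face bearing C12 and C14 | CC[C@@H](C)C(=O)C1=C(O)[C@](C)(CC=C(C)C)C(=O)[C@]2(C[C@@H]3[C@@H](CC[C@]3(C)O)[C@@]4(C)O[C@H]42)C1=O | intermediate
14 | CNP0236509.3: as 12 with C11 as CH2 and C10 as methyl carbinol, the C10 hydroxyl on the ring B face bearing ring C | CC[C@@H](C)C(=O)C1=C(O)[C@](C)(CC=C(C)C)C(=O)[C@]2(C[C@@H]3[C@@H](CC[C@]3(C)O)[C@@](C)(O)C2)C1=O | target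

Total step count: 6. Longest linear sequence: 5 steps (steps 2 to 6, from 4 and 5 to 14).

Steps most likely to fail

1. Step 4. The closed pyran may dominate so strongly that dehydration of the tertiary allylic alcohol, hydrogen shifts or conjugate addition of the carbinol outrun the cycloaddition, and ring-fusion or spiro selectivity may be low. The fallback builds ring C first by radical chemistry and ring B by ionic closure; it sets out from 3 and 9 and returns at 12. PhSH/AIBN in benzene at 80 °C should add a thiyl radical to C7 of 3, and the C8 radical closes 5-exo onto C9 of the enal (cis-1,2 product expected for a 1-substituted hex-5-enyl radical) to give the cyclopentane aldehyde sulfide F1. MeI/NaI in DMF then converts the phenyl sulfide through its methylsulfonium salt into the primary iodide F2. Knoevenagel condensation of F2 with 9 (ethylenediammonium diacetate) and tautomerisation gives the 5-alkenyl trione F3. K2CO3 in DMF should finally close ring B by C5-alkylation at C7 (six-membered ring; O-alkylation would need an eight-membered ring) to give 12, to be separated from stereoisomers.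

2. Step 3. Attack through the unsubstituted C5 or through oxygen, over-allylation, or weak facial discrimination by the catalyst may erode the yield and the C3 configuration. The fallback is the classical uncatalysed dearomative C-alkylation; it sets out from 7 and returns at 9. Prenyl bromide with NaOMe in MeOH at 0 °C should give 9 together with its C3 epimer F4; the two are diastereomers because of the acyl centre and are separated by preparative HPLC.

3. Step 6. Hydride addition to the hindered C4 ketone may compete with the slow SN2 opening at C11 beside the quaternary C5. The fallback gives up chemoselectivity and restores the ketone afterwards; it sets out from 13 and returns at 14. Excess LiAlH4 in THF at reflux should open the epoxide and reduce C4=O to the C4 carbinol F5, whose only secondary alcohol is then re-oxidised by Dess–Martin oxidation (CH2Cl2, NaHCO3).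

Further compounds
F1 | step 4 | 2-[3-hydroxy-3-methyl-2-(phenylsulfanylmethyl)cyclopentyl]propanal, ring substituents cis as in ring C of 12, C10 as a mixture | c1ccccc1SC[C@@H]2[C@@H](CC[C@]2(C)O)C(C)C=O
F2 | step 4 | 2-[3-hydroxy-2-(iodomethyl)-3-methylcyclopentyl]propanal, configured as F1 | IC[C@@H]1[C@@H](CC[C@]1(C)O)C(C)C=O
F3 | step 4 | 5-alkenyl trione: 9 carrying at C5 the C11H=C10(CH3) unit attached to C9 of the iodomethyl cyclopentanol | CC[C@@H](C)C(=O)C1=C(O)[C@](C)(CC=C(C)C)C(=O)C(C=C(C)[C@@H]2CC[C@](C)(O)[C@@H]2CI)C1=O
F4 | step 3 | C3 epimer of 9 | CC[C@@H](C)C(=O)C1=C(O)[C@@](C)(CC=C(C)C)C(=O)CC1=O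
F5 | step 6 | C4 carbinol of 14 (C4 as a mixture) | CC[C@@H](C)C(=O)C1=C(O)[C@](C)(CC=C(C)C)C(O)[C@]2(C[C@@H]3[C@@H](CC[C@]3(C)O)[C@@](C)(O)C2)C1=O
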